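**Remark on stereodescriptors.** The target is taken as (2R,4′R,8′S), which is the natural tocopherol arrangement; 8′ is S only because the 11′,12′-olefin raises the CIP rank of that arm. All methyl-bearing chain centres keep the spatial arrangement of (R)-citronellol throughout, and their R/S labels change between compounds only through CIP ranking. Which antipode of the acid in step 8 gives 2R cannot be predicted and is to be fixed by trial; the 2S product is a diastereomer and therefore recognisable.

## Strategy

The dihydropyran ring of the chroman is opened at C4–C4a and at O1–C2. This leads back to a monoacetylated methylhydroquinone, whose free OH (O1) and the one unsubstituted carbon ortho to it (C4a) act as an O,C-bis-nucleophile, and to a C20 (E)-allylic alcohol carrying both side-chain stereocentres, whose C1 and trisubstituted C2=C3 olefin become C4, C3 and the quaternary C2. One operation with a confined chiral Brønsted acid is to join the two: Friedel–Crafts allylation, then face-selective hydroalkoxylation that closes the ring and sets C2. The alcohol comes from (R)-citronellyl bromide by two isoprenoid homologations and one Ru–BINAP hydrogenation.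

Key step: step 8

## Route

Step 1
Reactants: 1 (R)-citronellyl bromide, (6R)-8-bromo-2,6-dimethyloct-2-ene
Product: 2 (6S)-6,10-dimethylundec-9-en-1-yne
Conditions: propyne, n-BuLi (2 equiv), TMEDA, Et2O–hexane, 0 °C to rt; then 1, THF, −78 °C to rt; H2O
Reagents that add atoms: propyne (CC#C)
Why: Alkylation of the propargyl dianion (1,3-dilithiopropyne): its sp3 carbanion end displaces the primary bromide by SN2 and protonation of the surviving acetylide should give the terminal alkyne, the stereocentre of 1 not being involved.

Step 2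
Reactants: 2 (6S)-6,10-dimethylundec-9-en-1-yne
Product: 4 (2E,7S)-3,7,11-trimethyldodeca-2,10-dien-1-ol, via alkenyldimethylalane 3 (not isolated)
Conditions: Me3Al, Cp2ZrCl2 (cat.), CH2Cl2, 0 °C to rt; then n-BuLi, (CH2O)n, THF, 0 °C to rt; aq. HCl
Reagents that add atoms: trimethylaluminium (C[Al](C)C); paraformaldehyde, reacting as formaldehyde (C=O)
Why: Negishi Zr-catalysed carboalumination adds Me and Al syn across the terminal alkyne with Me on the internal carbon, and the alkenylalanate is hydroxymethylated with retention, so the 2E geometry is fixed while the isolated trisubstituted olefin stays inert.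

Step 3
Reactants: 4 (2E,7S)-3,7,11-trimethyldodeca-2,10-dien-1-ol
Product: 5 (3R,7S)-3,7,11-trimethyldodec-10-en-1-ol
Conditions: H2 (100 atm), Ru(OAc)2[(S)-BINAP] (cat.), MeOH–H2O 95:5, 20 °C
Reagents that add atoms: none
Why: Noyori hydrogenation of an allylic alcohol: the hydroxyl-directed Ru–BINAP catalyst reduces only the 2,3-olefin and, with the (S)-ligand on the E-olefin (the pairing that turns geraniol into (R)-citronellol), should set 3R by catalyst control and leave the distal olefin untouched.

Step 4
Reactants: 5 (3R,7S)-3,7,11-trimethyldodec-10-en-1-ol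
Product: 6 (6S,10R)-12-bromo-2,6,10-trimethyldodec-2-ene
Conditions: CBr4, PPh3, CH2Cl2, 0 °C
Reagents that add atoms: carbon tetrabromide (BrC(Br)(Br)Br)
Why: Appel reaction of a primary alcohol under neutral conditions, which tolerates the olefin and does not touch either stereocentre.

Step 5
Reactants: 6 (6S,10R)-12-bromo-2,6,10-trimethyldodec-2-ene
Product: 7 (6R,10S)-6,10,14-trimethylpentadec-13-en-1-yne
Conditions: propyne, n-BuLi (2 equiv), TMEDA, Et2O–hexane, 0 °C to rt; then 6, THF, −78 °C to rt; H2O
Reagents that add atoms: propyne (CC#C)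
Why: Second propargyl-dianion alkylation (SN2 at the primary bromide), which adds the three carbons of the next isoprene unit and should leave a terminal alkyne.

Step 6
Reactants: 7 (6R,10S)-6,10,14-trimethylpentadec-13-en-1-yne
Product: 9 (2E,7R,11S)-3,7,11,15-tetramethylhexadeca-2,14-dien-1-ol, via alkenyldimethylalane 8 (not isolated)
Conditions: Me3Al, Cp2ZrCl2 (cat.), CH2Cl2, 0 °C to rt; then n-BuLi, (CH2O)n, THF, 0 °C to rt; aq. HCl
Reagents that add atoms: trimethylaluminium (C[Al](C)C); paraformaldehyde, reacting as formaldehyde (C=O)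
Why: Second Negishi carboalumination/hydroxymethylation, which should deliver the (E)-trisubstituted allylic alcohol stereospecifically by syn addition and retentive C–Al to C–C exchange.

Step 7
Reactants: 10 1-(4-hydroxy-3-methylphenyl)ethan-1-one
Product: 11 4-hydroxy-3-methylphenyl acetate
Conditions: mCPBA, CH2Cl2, 0 °C to rt
Reagents that add atoms: mCPBA (O=C(OO)c1cccc(Cl)c1)
Why: Baeyer–Villiger oxidation in which the electron-rich 4-hydroxyaryl group migrates in preference to methyl, placing the acetate unambiguously on the oxygen para to the free OH.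

Step 8
Reactants: 9 (2E,7R,11S)-3,7,11,15-tetramethylhexadeca-2,14-dien-1-ol; 11 4-hydroxy-3-methylphenyl acetate
Product: 13 (2R)-2,8-dimethyl-2-[(4R,8S)-4,8,12-trimethyltridec-11-en-1-yl]-3,4-dihydro-2H-chromen-6-yl acetate, via ortho-allylphenol 12 (not isolated)
Conditions: chiral confined imidodiphosphorimidate (IDPi) Brønsted acid (5 mol %, antipode selected for 2R), 5 Å MS, cyclohexane–CHCl3, 40 °C
Reagents that add atoms: none
Why: Proposed new method: the strong confined acid should ionise 9 to the (E)-allyl cation/IDPi-anion pair, which alkylates the only free position ortho to the phenol OH of 11 at its primary terminus (C4–C4a, Friedel–Crafts allylation; any O-allyl or tertiary-terminus adduct re-ionises and funnels to 12), and the same catalyst, hydrogen-bonded to the phenol, then protonates C3 of the trisubstituted olefin while O1 adds to C2 (O1–C2, Markovnikov hydroalkoxylation). The closest known reaction types are the acid-mediated condensation of hydroquinones with phytol or isophytol to racemic tocopherols and the confined-acid-catalysed asymmetric intramolecular hydroalkoxylation of unactivated olefins; their merger in one pot on a phenol/allylic alcohol pair is not established. The dihydropyran ring closes 6-endo-trig at the tertiary olefin carbon. C2 is the only new stereocentre and is to be fixed by the catalyst, which selects one face of the E-olefin in an asynchronous concerted protonation/C–O bond formation, the remote 4′ and 8′ centres exerting no bias. The step needs ortho-C attack over O-attack and over attack at the two ring positions next to the acetoxy group, which is secured by the free OH flanked by methyl and by the deactivating para-acetoxy group, and it needs the distal trisubstituted olefin to survive, which is expected because that olefin has no internal nucleophile, so its protonation is reversible and unproductive at 40 °C.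

Step 9
Reactants: 13 (2R)-2,8-dimethyl-2-[(4R,8S)-4,8,12-trimethyltridec-11-en-1-yl]-3,4-dihydro-2H-chromen-6-yl acetate
Product: 14 (2R)-2,8-dimethyl-2-[(4R,8S)-4,8,12-trimethyltridec-11-en-1-yl]-3,4-dihydro-2H-chromen-6-ol
Conditions: K2CO3 (cat.), MeOH (degassed), rt
Reagents that add atoms: none
Why: Base-catalysed transesterification (methanolysis) of the aryl acetate should free the 6-OH without touching the tertiary aryl ether, the olefin or any stereocentre.

## Compound list

1 | (R)-citronellyl bromide, (6R)-8-bromo-2,6-dimethyloct-2-ene | CC(C)=CCC[C@@H](C)CCBr | starting material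
2 | (6S)-6,10-dimethylundec-9-en-1-yne | CC(C)=CCC[C@@H](C)CCCC#C | intermediate
3 | dimethyl[(1E,6S)-2,6,10-trimethylundeca-1,9-dien-1-yl]alumane | CC(C)=CCC[C@@H](C)CCC/C(C)=C/[Al](C)C | intermediate (not isolated)
4 | (2E,7S)-3,7,11-trimethyldodeca-2,10-dien-1-ol | CC(C)=CCC[C@@H](C)CCC/C(C)=C/CO | intermediate
5 | (3R,7S)-3,7,11-trimethyldodec-10-en-1-ol | CC(C)=CCC[C@@H](C)CCC[C@@H](C)CCO | intermediate
6 | (6S,10R)-12-bromo-2,6,10-trimethyldodec-2-ene | CC(C)=CCC[C@@H](C)CCC[C@@H](C)CCBr | intermediate
7 | (6R,10S)-6,10,14-trimethylpentadec-13-en-1-yne | CC(C)=CCC[C@@H](C)CCC[C@@H](C)CCCC#C | intermediate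
8 | dimethyl[(1E,6R,10S)-2,6,10,14-tetramethylpentadeca-1,13-dien-1-yl]alumane | CC(C)=CCC[C@@H](C)CCC[C@@H](C)CCC/C(C)=C/[Al](C)C | intermediate (not isolated)
9 | (2E,7R,11S)-3,7,11,15-tetramethylhexadeca-2,14-dien-1-ol | CC(C)=CCC[C@@H](C)CCC[C@@H](C)CCC/C(C)=C/CO | intermediate
10 | 1-(4-hydroxy-3-methylphenyl)ethan-1-one | CC(=O)c1ccc(O)c(C)c1 | starting material
11 | 4-hydroxy-3-methylphenyl acetate | CC(=O)Oc1ccc(O)c(C)c1 | intermediate
12 | 4-hydroxy-3-methyl-5-[(2E,7R,11S)-3,7,11,15-tetramethylhexadeca-2,14-dien-1-yl]phenyl acetate | CC(C)=CCC[C@@H](C)CCC[C@@H](C)CCC/C(C)=C/Cc1cc(OC(C)=O)cc(C)c1O | intermediate (not isolated)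
13 | (2R)-2,8-dimethyl-2-[(4R,8S)-4,8,12-trimethyltridec-11-en-1-yl]-3,4-dihydro-2H-chromen-6-yl acetate | CC(C)=CCC[C@@H](C)CCC[C@@H](C)CCC[C@]1(C)CCc2cc(OC(C)=O)cc(C)c2O1 | intermediate
14 | (2R)-2,8-dimethyl-2-[(4R,8S)-4,8,12-trimethyltridec-11-en-1-yl]-3,4-dihydro-2H-chromen-6-ol | CC(C)=CCC[C@@H](C)CCC[C@@H](C)CCC[C@]1(C)CCc2cc(O)cc(C)c2O1 | target

## Count and risks

Total step count: 9. Longest linear sequence: 8 (steps 1–6, 8, 9).

**Step 8 (Proposed new method).** The C–O bond-forming protonation/cyclisation may proceed with poor facial selectivity, since the catalyst has to tell the two faces of an olefin whose substituents at C2 are methyl and a CH2 chain. The distal olefin may be protonated and then migrate or alkylate a second phenol. The water released may throttle the acid. The fallback uses known chemistry and relays the chirality of an asymmetric epoxidation through a temporary C3 oxygen; it sets out from 9 and comes back at 14.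
- Sharpless epoxidation of 9 (Ti(OiPr)4, L-(+)-diethyl tartrate, t-BuOOH, 4 Å MS, CH2Cl2, −20 °C) should give the (2S,3S)-epoxy alcohol F1.
- Tf2O and 2,6-lutidine at −78 °C convert it to the epoxy triflate F2.
- Commercial 4-methoxy-2-methylphenol is brominated ortho to the OH (NBS, cat. i-Pr2NH, CH2Cl2) to 2-bromo-4-methoxy-6-methylphenol F3.
- F3 is turned into its C,O-dianion (t-BuLi, THF, −78 °C) and C-alkylated by F2 to the epoxy phenol F4.
- Camphorsulfonic acid added to the same flask should close the ring 6-endo, with inversion at the tertiary epoxide carbon, to the (2R,3S)-chroman-3-ol F5.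
- Barton–McCombie removal of the C3 hydroxyl follows: the xanthate F6 (NaH, CS2, MeI) is reduced with Bu3SnH/AIBN to the methyl ether F7.
- NaSEt in DMF at 130 °C cleaves the methyl ether to 14.

**Step 5 (and its twin, step 1).** SN2 at the unactivated primary bromide may be slow, so that E2 elimination by the strongly basic dianion and ambident propargyl/allenyl alkylation compete. The fallback sets out from 6 and comes back at 7. Bromide 6 is alkylated with the softer, silyl-masked monoanion of 1-(trimethylsilyl)propyne (n-BuLi, THF, −78 °C to rt) to the silyl alkyne F8, which K2CO3 in MeOH desilylates to 7.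

**Step 3.** Facial selectivity may be incomplete, or the allylic olefin may migrate if the hydrogen pressure drops; either gives the 3-epimer, which could not be removed later. The fallback sets out from 2 and comes back at 5. Carboalumination of 2 as in step 2, quenched with ethyl chloroformate instead of formaldehyde, gives the ethyl (2E)-dienoate F9. Copper hydride-catalysed asymmetric conjugate reduction (CuCl, NaOt-Bu, p-tol-BINAP antipode chosen for 3R, polymethylhydrosiloxane, toluene) should give the saturated ester F10. LiAlH4 reduces F10 to 5.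

## Further compounds

F1 | step 8 | [(2S,3S)-3-methyl-3-[(4R,8S)-4,8,12-trimethyltridec-11-en-1-yl]oxiran-2-yl]methanol | CC(C)=CCC[C@@H](C)CCC[C@@H](C)CCC[C@@]1(C)[C@H](CO)O1
F2 | step 8 | [(2S,3S)-3-methyl-3-[(4R,8S)-4,8,12-trimethyltridec-11-en-1-yl]oxiran-2-yl]methyl trifluoromethanesulfonate | CC(C)=CCC[C@@H](C)CCC[C@@H](C)CCC[C@@]1(C)[C@H](COS(=O)(=O)C(F)(F)F)O1
F3 | step 8 | 2-bromo-4-methoxy-6-methylphenol | COc1cc(C)c(O)c(Br)c1
F4 | step 8 | 4-methoxy-2-methyl-6-{[(2S,3S)-3-methyl-3-[(4R,8S)-4,8,12-trimethyltridec-11-en-1-yl]oxiran-2-yl]methyl}phenol | CC(C)=CCC[C@@H](C)CCC[C@@H](C)CCC[C@@]1(C)[C@H](Cc2cc(OC)cc(C)c2O)O1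
F5 | step 8 | (2R,3S)-6-methoxy-2,8-dimethyl-2-[(4R,8S)-4,8,12-trimethyltridec-11-en-1-yl]-3,4-dihydro-2H-chromen-3-ol | CC(C)=CCC[C@@H](C)CCC[C@@H](C)CCC[C@]1(C)[C@@H](O)Cc2cc(OC)cc(C)c2O1
F6 | step 8 | O-[(2R,3S)-6-methoxy-2,8-dimethyl-2-[(4R,8S)-4,8,12-trimethyltridec-11-en-1-yl]-3,4-dihydro-2H-chromen-3-yl] S-methyl carbonodithioate | CC(C)=CCC[C@@H](C)CCC[C@@H](C)CCC[C@]1(C)[C@@H](OC(=S)SC)Cc2cc(OC)cc(C)c2O1
F7 | step 8 | (2R)-6-methoxy-2,8-dimethyl-2-[(4R,8S)-4,8,12-trimethyltridec-11-en-1-yl]-3,4-dihydro-2H-chromene | CC(C)=CCC[C@@H](C)CCC[C@@H](C)CCC[C@]1(C)CCc2cc(OC)cc(C)c2O1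
F8 | step 5 | trimethyl[(6R,10S)-6,10,14-trimethylpentadec-13-en-1-yn-1-yl]silane | CC(C)=CCC[C@@H](C)CCC[C@@H](C)CCCC#C[Si](C)(C)C
F9 | step 3 | ethyl (2E,7S)-3,7,11-trimethyldodeca-2,10-dienoate | CC(C)=CCC[C@@H](C)CCC/C(C)=C/C(=O)OCC
F10 | step 3 | ethyl (3R,7S)-3,7,11-trimethyldodec-10-enoate | CC(C)=CCC[C@@H](C)CCC[C@@H](C)CC(=O)OCC
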